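The route rests on disconnecting the C6–O and C8–O bonds of ring A, so that rings A, B and C, the oxygens at C5, C7 and C4' and the 2S centre all come from (2S)-naringenin. The key step converts both aryl C–Br bonds of a 6,8-dibromo-5,7,4'-trimethoxyflavanone into C–OH in one pot by double Miyaura borylation and perborate oxidation. It exploits the fact that C6 and C8 are the only free ring A carbons, each ortho or para to O1 and to the oxygens on C5 and C7, so bromination marks them selectively, while the weak base spares the C2–O1 bond of ring C. Base-free methylations before and after complete the target.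

Key step: step 3

Remark: (2S)-naringenin 1 is assumed to be available in high enantiomeric purity (purchased, or from enzymatic hydrolysis of naringin), because the route carries the C2 centre through and never creates it.

Step 1
Reactants: 1 (2S)-naringenin; 2 iodomethane
Product: 3 (2S)-5,7-dimethoxy-2-(4-methoxyphenyl)chroman-4-one
Conditions: MeI (excess), Ag2O, DMF, rt, dark, Ar
Reagents that add atoms: iodomethane, CI
Why: Ag2O-promoted Williamson-type O-methylation (Purdie conditions) should etherify the 7-OH and 4'-OH and, with excess reagent, the hydrogen-bonded 5-OH, and because no soluble strong base is present the flavanone should not open to the chalcone, so the 2S centre of 1 is kept.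

Step 2
Reactants: 3 (2S)-5,7-dimethoxy-2-(4-methoxyphenyl)chroman-4-one; 4 N-bromosuccinimide
Product: 5 (2S)-6,8-dibromo-5,7-dimethoxy-2-(4-methoxyphenyl)chroman-4-one
Conditions: NBS (2.2 equiv), DMF, 0 °C to rt, dark
Reagents that add atoms: N-bromosuccinimide, O=C1CCC(=O)N1Br
Why: Electrophilic aromatic bromination with NBS should go only to C6 and C8, the two unsubstituted ring A carbons that each lie ortho or para to three oxygen donors, while the less activated ring B, the C3 methylene and the C2 centre are left alone under these neutral, polar, dark conditions.

Step 3
Reactants: 5 (2S)-6,8-dibromo-5,7-dimethoxy-2-(4-methoxyphenyl)chroman-4-one; 6 bis(pinacolato)diboron; 7 sodium perborate (NaBO3·4H2O)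
Product: 9 (2S)-6,8-dihydroxy-5,7-dimethoxy-2-(4-methoxyphenyl)chroman-4-one, via 6,8-bis(pinacolboryl)flavanone 8 (not isolated)
Conditions: Pd(OAc)2 (10 mol%), SPhos (20 mol%), B2pin2 (4 equiv), KOAc (6 equiv), degassed 1,4-dioxane, 85 °C; then NaBO3·4H2O (excess), THF/H2O, 0 °C to rt; aq. NH4Cl work-up under Ar
Reagents that add atoms: sodium perborate, [Na+].[O-]OB=O (the two new oxygen atoms of 9); bis(pinacolato)diboron, CC1(C)OB(OC1(C)C)B1OC(C)(C)C(C)(C)O1 (the boryl groups of intermediate 8 only)
Why: Zerovalent palladium, formed in situ from Pd(OAc)2 and SPhos, inserts into each aryl C–Br bond, bromide on divalent palladium is exchanged for acetate, the acetate complex transmetalates with B2pin2 and reductive elimination forms the aryl–boron bond, twice over, to give 8, after which hydroperoxide released from perborate adds to each boron and a 1,2-shift of the aryl group from boron to oxygen followed by hydrolysis gives the two phenols. The closest known reaction type is the Miyaura borylation of doubly ortho-substituted, electron-rich aryl halides with bulky dialkylbiarylphosphine ligands, combined with the standard oxidation of aryl boronic esters to phenols. No ring is closed and no stereocentre is created, and the existing 2S centre should survive because KOAc and perborate are too weakly basic to enolize C3 and expel O1 by retro-oxa-Michael opening. Site selectivity is already built into 5, where bromine sits only on C6 and C8, so the step needs chemoselectivity for C–Br over the enolizable ketone, which the acetate base secures by ruling out ketone α-arylation. The main threats are protodebromination at the doubly oxygen-flanked carbons and protodeboronation of the 2,6-dialkoxyaryl boronates, which the electron-rich bulky ligand, anhydrous borylation with excess B2pin2 and immediate oxidation without isolation are meant to counter. The new hydroxyls are meta to the ketone-bearing C4a, so Dakin-type cleavage of the aryl ketone by peroxide is not expected.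

Step 4
Reactants: 9 (2S)-6,8-dihydroxy-5,7-dimethoxy-2-(4-methoxyphenyl)chroman-4-one; 2 iodomethane
Product: 10 (2S)-5,6,7,8-tetramethoxy-2-(4-methoxyphenyl)chroman-4-one
Conditions: MeI (excess), Ag2O, DMF, rt, dark, Ar
Reagents that add atoms: iodomethane, CI
Why: The same Ag2O-promoted Williamson-type O-methylation should convert the two free, non-chelated phenols at C6 and C8 into methyl ethers without any base strong enough to open ring C, so the 2S centre is retained and the target results.

Compound list
1 | (2S)-naringenin, (2S)-5,7-dihydroxy-2-(4-hydroxyphenyl)chroman-4-one | Oc1ccc([C@@H]2CC(=O)c3c(O)cc(O)cc3O2)cc1 | starting material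
2 | iodomethane | CI | starting material
3 | (2S)-5,7-dimethoxy-2-(4-methoxyphenyl)chroman-4-one | COc1ccc([C@@H]2CC(=O)c3c(OC)cc(OC)cc3O2)cc1 | intermediate
4 | N-bromosuccinimide | O=C1CCC(=O)N1Br | starting material
5 | (2S)-6,8-dibromo-5,7-dimethoxy-2-(4-methoxyphenyl)chroman-4-one | COc1ccc([C@@H]2CC(=O)c3c(OC)c(Br)c(OC)c(Br)c3O2)cc1 | intermediate
6 | bis(pinacolato)diboron | CC1(C)OB(OC1(C)C)B1OC(C)(C)C(C)(C)O1 | starting material
7 | sodium perborate, NaBO3 (used as NaBO3·4H2O) | [Na+].[O-]OB=O | starting material
8 | (2S)-5,7-dimethoxy-2-(4-methoxyphenyl)-6,8-bis(4,4,5,5-tetramethyl-1,3,2-dioxaborolan-2-yl)chroman-4-one | COc1ccc([C@@H]2CC(=O)c3c(OC)c(B4OC(C)(C)C(C)(C)O4)c(OC)c(B4OC(C)(C)C(C)(C)O4)c3O2)cc1 | intermediate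
9 | (2S)-6,8-dihydroxy-5,7-dimethoxy-2-(4-methoxyphenyl)chroman-4-one | COc1ccc([C@@H]2CC(=O)c3c(OC)c(O)c(OC)c(O)c3O2)cc1 | intermediate
10 | (2S)-5,6,7,8-tetramethoxy-2-(4-methoxyphenyl)chroman-4-one, (2S)-5,6,7,8,4'-pentamethoxyflavanone | COc1ccc([C@@H]2CC(=O)c3c(OC)c(OC)c(OC)c(OC)c3O2)cc1 | target

Total step count: 4
Longest linear sequence: 4 steps (1 to 3 to 5 to 9 to 10)

Steps most likely to fail

Step 3. The second, more hindered C–Br bond may borylate incompletely, bromine may be lost reductively, the boronates may protodeboronate before oxidation, or prolonged heating may erode the C2 configuration. The fallback sets out from 5 and replaces palladium borylation by copper-mediated C–O coupling on a substrate whose ketone is masked. Reduction with NaBH4 in MeOH/THF at 0 °C should give (2S,4S)-6,8-dibromo-5,7-dimethoxy-2-(4-methoxyphenyl)chroman-4-ol F1 (the 2,4-cis alcohol is expected; the C4 configuration is irrelevant because it is erased later). With no carbonyl left there is no enolate pathway, so strong base can no longer open ring C or epimerize C2. Ullmann-type methoxylation with CuBr and excess NaOMe in MeOH/DMF at about 110 °C should then replace both bromines directly by methoxy groups to give (2S,4S)-5,6,7,8-tetramethoxy-2-(4-methoxyphenyl)chroman-4-ol F2. Oxidation of the benzylic alcohol with Dess–Martin periodinane and NaHCO3 in CH2Cl2 comes back to the route at the target 10, bypassing 8 and 9.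

Step 1. The hydrogen-bonded 5-OH may be etherified incompletely, C-methylation of the phloroglucinol-type ring A may compete, or adventitious basicity may open ring C to the chalcone and erode the C2 configuration. The fallback sets out from 1 and separates the easy from the difficult hydroxyls with two neutral, strictly O-selective methods. Me3SiCHN2 in MeOH/toluene at rt should methylate the acidic 7-OH and the 4'-OH and leave the chelated phenol, giving (2S)-5-hydroxy-7-methoxy-2-(4-methoxyphenyl)chroman-4-one F3. Mitsunobu etherification (MeOH, PPh3, DIAD, THF, 0 °C to rt) should then methylate the 5-OH and come back to the route at 3.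

Step 4. One-electron oxidation of the very electron-rich diphenol by Ag2O may lead to quinoid decomposition, or the doubly flanked 6-OH may be methylated incompletely. The fallback sets out from 9 and uses Mitsunobu etherification (MeOH, PPh3, DIAD, THF, 0 °C to rt), which is neutral, non-oxidizing and too weakly basic to enolize C3, and comes back to the route at 10. No new compound (F0) arises on this detour.

Further compounds
F1 | step 3 | (2S,4S)-6,8-dibromo-5,7-dimethoxy-2-(4-methoxyphenyl)chroman-4-ol | COc1ccc([C@@H]2C[C@H](O)c3c(OC)c(Br)c(OC)c(Br)c3O2)cc1
F2 | step 3 | (2S,4S)-5,6,7,8-tetramethoxy-2-(4-methoxyphenyl)chroman-4-ol | COc1ccc([C@@H]2C[C@H](O)c3c(OC)c(OC)c(OC)c(OC)c3O2)cc1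
F3 | step 1 | (2S)-5-hydroxy-7-methoxy-2-(4-methoxyphenyl)chroman-4-one | COc1ccc([C@@H]2CC(=O)c3c(O)cc(OC)cc3O2)cc1
F0 | step 4 | none | none
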